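Atoms are numbered 1–27 in the order in which they appear in the target SMILES (C1 methyl, C2, C3, N4, C5 … C26, O27); compound numbers are those of the steps below.

## The problem

Target 46 is a caged hexacycle. Pyrrolidinone ring A (N4, C3, C2, C26, C21) and piperidine ring B share the N4–C21 bond; rings B and C form a 2-azabicyclo[3.2.1]octane with C21 and C23 as bridgeheads; cycloheptane ring D, cyclopentene ring E (C12=C13) and a δ-lactone (C14–C17, O19, C20) are fused around C14. The core difficulty is three contiguous fully substituted carbons: the aza-quaternary C21 and the vicinal all-carbon quaternary pair C23/C14. The vicinal pair C6/C23 can be fixed on a small ring before the polycycle exists, whereas C9 lies 1,4 to both across ring D and must be set by a reagent. Once C23 stands it can direct C21 (1,3 across ring B), and C21/C23 then dictate C14 and C20, because ring C and the lactone can only close cis; C2 is α to the C26 ketone and is settled by equilibration. The fragile elements are the enolisable α-amino ketone, the tertiary amine (no ozone or strong oxidants late), the lactone, the neopentyl primary alcohol, and the C12=C13 alkene, whose migration to C9=C13 would erase C9. The enabling feature is that ring A is the sum of a C3–N4–C21 azomethine ylide and a C2=C26 two-carbon unit: while ring C is open, C21 belongs to ring B alone and can be the sp2 carbon of a ketimine, and the C26 carbonyl can be carried as the nitro group of a nitroalkene.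

## Retrosynthesis

**46 ⇒ 41 (no skeletal bond cut).** The C24 benzyl ether and the C26 silyl ether of 43 are the last masks; they are removed around a final reoxidation at C26 (44, 45). The C12=C13 alkene is traced through enol triflate 42 to ketone 41. A C12 carbonyl is accepted because it is what makes C14 electrophilic in the preceding step; the forward sequence must enolise 41 toward C13, not C11.

**41 ⇒ 39 (cut C20–C14 and O19–C17).** A ketyl at C20 adds to the β-carbon of the C12 enone and the resulting alkoxide closes the lactone on the C17 ester. A radical is preferred over a polar addition because C14 becomes quaternary next to quaternary C23. The tether C21–C22–C23 forces attack on the correct face of C14; the reaction has to tolerate an aldehyde that is α to the amine.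

**39 ⇒ 33 (functional-group changes only).** The C26 ketone is an α-amino ketone and would not survive the reductant, so it passes this stage as a silyl-protected carbinol (35 → 36 → 37). C20 is carried as CH2OTBS, not as an acetal or ester: an acetal next to a protonated amine is hard to hydrolyse, and a conjugating group on C21 would reverse the polarity of the ylide. It is released and oxidised just before use (38, 39).

**33 ⇒ 25 + 29 + 30 (cut C3–C2 and C21–C26; the key step).** Ring A and the aza-quaternary C21 come from ketimine 25, one carbon from triflate 30 and (E)-1-nitropropene 29. This cut is made before ring C exists, because afterwards C21 would be a bridgehead and could not be part of a C=N bond. The precursor 25 has three stereocentres instead of six and no ring A. The forward reaction must place C26 on the face of ring B opposite C14.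

**25 ⇒ 23 ⇒ 21 (cut N4=C21).** Ring B closes by Staudinger–aza-Wittig reaction of a C5 azide with the C21 ketone. The ketone is unmasked from a 1,1-disubstituted alkene (22 → 23) and the azide comes from the C5 alcohol of 21. Nitrogen is introduced only after C14 has become an alkene carbon, so that no carbonyl γ to C5 can participate.

**21 ⇒ 20 (cut C13=C14).** Ring D closes by intramolecular aldol condensation of the cyclopentanone of 20 onto the C14 ketone, which gives the tetrasubstituted enone with its side chain in one step. A metathesis at C7/C8 or a cross-coupling on a 1,3-diketone would leave the enone or its regiochemistry still to be solved. Only the C13 enolate can form an unstrained ring.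

**20 ⇒ 14 (cut C15–C16 and C14–C15).** The γ-keto ester arises from methyl ketone 17 and methyl bromoacetate 18 (19); the methyl ketone arises from lactone 14 and methyllithium 15 (16). The lactone therefore serves as the C14 acyl group and as the protected C5 oxygen.

**14 ⇒ 8 (cut C23–C22 and C23–C24).** Two enolate alkylations of γ-butyrolactone 8 build C23. The C6 side chain sends each electrophile to the opposite face, so the order (9 first, then 13) fixes the C6/C23 relationship. The three-carbon reagent 13 (from diol 11 via 12) carries C20–C22 with C21 masked as a methylidene.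

**8 ⇒ 7 ⇒ 4 + 5 (C6–H, then cut C6–C7).** C6 is set by catalyst-controlled conjugate reduction of butenolide 7, independent of the remote C9. Butenolide 7 is assembled from vinyl ketal 4 and 4-bromofuranone 5 by hydroboration and B-alkyl Suzuki–Miyaura coupling.

**4 ⇒ 3 ⇒ 1 + 2 (cut C9–C8).** C9 comes from rhodium-catalysed asymmetric conjugate vinylation of cyclopentenone 1 with 2. Nitroalkene 29 is made from nitromethane 26 and acetaldehyde 27 via 28.

## Roads not taken

**Alternative 1:** The cut is C5–C6, ring B closing last. An N-methoxymethyl group on N4 would ionise to a methylene iminium, which the C6 terminus of a ring D allylsilane (silicon on C8) attacks; this gives the 7,8-didehydro compound A1, and hydrogenation would finish the synthesis. Its merits are real: iminium–allylsilane closures of six-membered rings are dependable, C6 is set in the closure, and the end-game after the key step is one operation. In that respect it is better than the chosen plan, whose key step is followed by eleven steps. Its weakness is that the step solves none of the three quaternary centres. Rings A, C, D, E, the lactone and the aza-quaternary C21 must all exist before it, on a secondary amine flanked by a quaternary carbon and a ketone, and the allylsilane needs a defined C8 centre. A1 must also be hydrogenated at C7=C8 without touching C12=C13. The chosen plan sets against this that C21 and ring A are made in the same step, on an intermediate where ring B has been closed early by a robust condensation.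

**Alternative 2:** The cut is C13–C14, ring D closing by a seven-exo Heck reaction of a cyclopentenyl triflate onto an exocyclic C14=C15 alkene on ring C; β-hydride elimination gives diene A2. Migratory insertion copes well with building a quaternary carbon, and the C12=C13 alkene comes directly from the triflate, so no ring E oxygen has to be removed later. That is a clear advantage over the chosen plan, which spends two steps deleting the C12 carbonyl. The weak points are the seven-membered closure onto an alkene flanked by quaternary C23, which must compete with triflate reduction, and the C14 configuration, which rests on facial selectivity instead of a tether. After A2 the C15=C16 alkene must be reduced beside C12=C13, C17 oxidised, the lactone closed and three protecting groups removed. The aza-quaternary centre and rings A–C must again be in place first. The chosen plan answers with a tether-controlled C14 and with stereocentres set either by catalysts or on a five-membered lactone.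

**Alternative 3:** The cuts are C13–C9, C12–C11 and C11–C10: a Pauson–Khand reaction of an ethynyl group on C14 with the terminal alkene of a C6 butenyl chain and CO closes rings D and E at once to give enone A3. No other route forms three C–C bonds and two rings in one step, and it is the most convergent. However, Pauson–Khand closures that form a seven-membered ring are much less reliable than those giving five- or six-membered rings, C9 is set in the cyclisation with no obvious bias, and the amine can bind the cobalt. A3 also carries a C11 carbonyl that must be excised without moving the C12=C13 alkene, which is harder than the triflate reduction of the chosen plan. Both routes carry a superfluous ring E carbonyl; in the chosen plan it is the activating group for the C20–C14 bond, in this one it is only overhead.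

Key step: step 19

Remarks on the chemistry (assumptions):
- The natural C2 configuration (methyl on the face of ring A that carries C22, away from the C20–O19 bond) is taken to be the thermodynamically preferred epimer of the α-amino ketone, so equilibration at the ketone stage converges on it.
- Compounds 2, 5, 9, 11, 15, 18 and 30 are taken as commercial.
- The C26 carbinol and nitro centres and C13 of 40/41 are drawn as one epimer for definiteness; all three centres are erased later.

## Steps

Step 1
Reactants: 1 cyclopent-2-en-1-one; 2 potassium vinyltrifluoroborate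
Product: 3 (S)-3-vinylcyclopentan-1-one
Conditions: [Rh(cod)2]PF6 (3 mol %), (S)-BINAP, toluene/H2O, 100 °C
Reagents that add atoms: none
Why: Rhodium-catalysed asymmetric conjugate addition of an alkenylboron reagent (Hayashi–Miyaura reaction); the BINAP complex of monovalent rhodium delivers the vinyl group to one face of the enone and sets C9 (ligand enantiomer chosen for S).

Step 2
Reactants: 3 (S)-3-vinylcyclopentan-1-one
Product: 4 (7S)-7-vinyl-1,4-dioxaspiro[4.4]nonane
Conditions: ethylene glycol, PPTS, benzene, reflux (Dean–Stark)
Reagents that add atoms: ethylene glycol, OCCO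
Why: Acid-catalysed ketalisation; the ketone must be masked for the borane, hydride and enolate steps that follow, and the β-stereocentre is not affected.

Step 3
Reactants: 4 (7S)-7-vinyl-1,4-dioxaspiro[4.4]nonane; 5 4-bromofuran-2(5H)-one
Product: 7 4-{2-[(7S)-1,4-dioxaspiro[4.4]nonan-7-yl]ethyl}furan-2(5H)-one, via alkyl-9-BBN adduct 6 (not isolated)
Conditions: 9-BBN, THF, 0 °C→rt; then 5, PdCl2(dppf) (5 mol %), AsPh3, Cs2CO3, DMF/H2O, rt
Reagents that add atoms: none
Why: Anti-Markovnikov hydroboration followed by B-alkyl Suzuki–Miyaura coupling with the vinylogous acyl bromide joins C7 to C6; no stereocentre is formed.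

Step 4
Reactants: 7 4-{2-[(7S)-1,4-dioxaspiro[4.4]nonan-7-yl]ethyl}furan-2(5H)-one
Product: 8 (4S)-4-{2-[(7S)-1,4-dioxaspiro[4.4]nonan-7-yl]ethyl}dihydrofuran-2(3H)-one
Conditions: Cu(OAc)2·H2O (5 mol %), (R)-p-tol-BINAP, (EtO)2MeSiH, t-BuOH, toluene, 0 °C→rt
Reagents that add atoms: none
Why: Copper hydride-catalysed asymmetric conjugate reduction of a β-substituted butenolide; the chiral bisphosphine sets C6 (ligand enantiomer chosen for 4S) and the remote C9 centre has no say.

Step 5
Reactants: 8 (4S)-4-{2-[(7S)-1,4-dioxaspiro[4.4]nonan-7-yl]ethyl}dihydrofuran-2(3H)-one; 9 benzyl chloromethyl ether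
Product: 10 (3R,4S)-3-(benzyloxymethyl)-4-{2-[(7S)-1,4-dioxaspiro[4.4]nonan-7-yl]ethyl}dihydrofuran-2(3H)-one
Conditions: LiN(i-Pr)2, THF, −78 °C; then 9, −78→−40 °C
Reagents that add atoms: none
Why: Lactone enolate alkylation; the electrophile enters trans to the C4 side chain, and this centre is re-formed in step 8, so only the order of the two alkylations matters.

Step 6
Reactants: 11 2-methylidenepropane-1,3-diol
Product: 12 2-{[(tert-butyldimethylsilyl)oxy]methyl}prop-2-en-1-ol
Conditions: NaH (1 equiv), THF, 0 °C; then TBSCl
Reagents that add atoms: tert-butyldimethylsilyl chloride, CC(C)(C)[Si](C)(C)Cl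
Why: Monosilylation of a symmetric diol through its mono-alkoxide.

Step 7
Reactants: 12 2-{[(tert-butyldimethylsilyl)oxy]methyl}prop-2-en-1-ol
Product: 13 {[2-(bromomethyl)prop-2-en-1-yl]oxy}(tert-butyl)dimethylsilane
Conditions: CBr4, PPh3, CH2Cl2, 0 °C
Reagents that add atoms: carbon tetrabromide, BrC(Br)(Br)Br
Why: Appel bromination of a primary allylic alcohol under neutral conditions that spare the silyl ether.

Step 8
Reactants: 10 (3R,4S)-3-(benzyloxymethyl)-4-{2-[(7S)-1,4-dioxaspiro[4.4]nonan-7-yl]ethyl}dihydrofuran-2(3H)-one; 13 {[2-(bromomethyl)prop-2-en-1-yl]oxy}(tert-butyl)dimethylsilane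
Product: 14 (3S,4S)-3-(benzyloxymethyl)-3-[2-({[tert-butyldimethylsilyl]oxy}methyl)prop-2-en-1-yl]-4-{2-[(7S)-1,4-dioxaspiro[4.4]nonan-7-yl]ethyl}dihydrofuran-2(3H)-one
Conditions: LiN(i-Pr)2, THF/DMPU, −78 °C; then 13, −78→−30 °C
Reagents that add atoms: none
Why: Second enolate alkylation with a reactive allylic bromide creates quaternary C23; the bromide again approaches anti to the C4 side chain, which leaves C24 cis and C22 trans to C7 as the target requires, and the low temperature suppresses β-elimination of benzyloxide.

Step 9
Reactants: 14 quaternary lactone (name as in step 8); 15 methyllithium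
Product: 16 hydroxy methyl ketone (C14 ketone with C15 methyl and free C5–OH; in equilibrium with its cyclic hemiketal)
Conditions: MeLi (1.1 equiv), THF, −78 °C; aq NH4Cl
Reagents that add atoms: none
Why: Single addition of an organolithium to a hindered lactone; the tetrahedral lithium alkoxide persists at −78 °C and collapses to the methyl ketone only on work-up.

Step 10
Reactants: 16 hydroxy methyl ketone
Product: 17 C5 triethylsilyl ether of 16
Conditions: Et3SiCl, imidazole, CH2Cl2, 0 °C
Reagents that add atoms: chlorotriethylsilane, CC[Si](Cl)(CC)CC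
Why: Silylation of the primary hydroxyl traps the open-chain ketone, so that the next step has a single acidic site.

Step 11
Reactants: 17 C5 triethylsilyl ether; 18 methyl bromoacetate
Product: 19 γ-keto ester (C14 ketone carrying CH2CH2CO2Me)
Conditions: LiN(i-Pr)2, THF, −78 °C; then 18, DMPU, −78→−40 °C
Reagents that add atoms: none
Why: Kinetic enolate alkylation; C23 is quaternary, so the ketone can enolise only toward the C15 methyl group.

Step 12
Reactants: 19 γ-keto ester
Product: 20 hydroxy diketone (free cyclopentanone and C5–OH)
Conditions: AcOH/THF/H2O (3:1:1), 40 °C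
Reagents that add atoms: water, O
Why: Mild acid hydrolysis removes the dioxolane and the primary triethylsilyl ether, while the primary TBS ether, benzyl ether and methyl ester survive.

Step 13
Reactants: 20 hydroxy diketone
Product: 21 bicyclic enone alcohol (rings D and E; C12 ketone, C13=C14)
Conditions: NaOMe, MeOH, 50 °C
Reagents that add atoms: none
Why: Intramolecular aldol condensation (seven-enolexo-exo-trig); only the C13 enolate can reach a carbonyl through an unstrained ring, and dehydration to the conjugated tetrasubstituted enone drives the closure. No stereocentre is formed and C9 is not acidic.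

Step 14
Reactants: 21 bicyclic enone alcohol
Product: 22 C5 azide
Conditions: PPh3, DIAD, (PhO)2P(O)N3, THF, 0 °C→rt
Reagents that add atoms: diphenylphosphoryl azide, [N-]=[N+]=NP(=O)(Oc1ccccc1)Oc1ccccc1
Why: Mitsunobu azidation of the primary alcohol; C14 is now an alkene carbon, so no neighbouring carbonyl can intercept the activated oxygen.

Step 15
Reactants: 22 C5 azide
Product: 23 azido ketone (C21 ketone)
Conditions: OsO4 (2 mol %), NaIO4, 2,6-lutidine, dioxane/H2O, rt
Reagents that add atoms: osmium tetroxide, O=[Os](=O)(=O)=O; sodium periodate, [Na+].[O-]I(=O)(=O)=O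
Why: Lemieux–Johnson cleavage of the electron-rich 1,1-disubstituted alkene; the tetrasubstituted, electron-poor enone is not dihydroxylated.

Step 16
Reactants: 23 azido ketone
Product: 25 tricyclic ketimine (rings B D E), via iminophosphorane 24 (not isolated)
Conditions: PPh3, toluene, rt→90 °C
Reagents that add atoms: none
Why: Staudinger reduction to the iminophosphorane and intramolecular aza-Wittig reaction with the C21 ketone close the six-membered ring B; the C12 carbonyl and the ester are out of reach.

Step 17
Reactants: 26 nitromethane; 27 acetaldehyde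
Product: 28 1-nitropropan-2-ol
Conditions: NaOH (cat.), MeOH/H2O, 0 °C
Reagents that add atoms: none
Why: Henry reaction.

Step 18
Reactants: 28 1-nitropropan-2-ol
Product: 29 (E)-1-nitroprop-1-ene
Conditions: MsCl, Et3N, CH2Cl2, −20 °C→rt
Reagents that add atoms: none
Why: Mesylation and E1cB elimination give the conjugated nitroalkene as the more stable E isomer; it is used freshly distilled.

Step 19
Reactants: 25 tricyclic ketimine; 30 (trimethylsilyl)methyl trifluoromethanesulfonate; 29 (E)-1-nitroprop-1-ene
Product: 33 nitro indolizidine (ring A closed; aza-quaternary C21), via iminium triflate 31 (not isolated), via azomethine ylide 32 (not isolated)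
Conditions: 30, CH2Cl2, rt; solvent exchange; then 29 (3 equiv), CsF, MeCN, 0 °C→rt
Reagents that add atoms: none
Why: N4 of 25 is alkylated by 30 to the N-(trimethylsilylmethyl)iminium salt 31, and fluoride removes silicon to leave the non-stabilised azomethine ylide 32 (C3–N4–C21). The closest known reaction type is the desilylative generation of non-stabilised azomethine ylides from imines and their (3+2) cycloaddition to nitroalkenes, which gives 3-nitropyrrolidines. Ring A closes in a concerted, suprafacial but asynchronous (3+2) cycloaddition in which C3–C2 forms ahead of C21–C26. The ylide carries its charge mainly on the unsubstituted C3, which attacks the β-carbon of 29 (C2) while the nitro-bearing carbon C26 closes on C21; the non-conjugating CH2OTBS group on C21 keeps this polarisation. For C21, ring B of 32 should adopt the half-chair with C7 and C24 pseudo-equatorial and C14 pseudo-axial, so that C14 and the rings behind it shield one face and 29 arrives on the face of C24 and H6, leaving C20 cis to C14 as ring C will need. C2 and C26 are set trans by the E alkene; which way the nitro group points decides C2 relative to C21, but C26 becomes sp2 in step 20 and C2 is α to that ketone, so both adducts converge. The tetrasubstituted enone is too hindered to compete with the excess nitroalkene, and proton transfer within 31 or 32 is limited by fast trapping. The centre is made at this stage because after ring C closure C21 would be a bridgehead and could no longer be the carbon of a C=N bond.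

Step 20
Reactants: 33 nitro indolizidine
Product: 35 C26 ketone, via sodium nitronate 34 (not isolated)
Conditions: NaOMe, MeOH, 0 °C; then aq TiCl3, NH4OAc (pH 5–6), THF, 0 °C→rt
Reagents that add atoms: water, O
Why: Reductive Nef reaction: trivalent titanium reduces the nitronate to the imine, which hydrolyses in the buffer; the short, cold nitronate stage and the near-neutral medium are chosen to avoid retro-Mannich opening at C21–C26.

Step 21
Reactants: 35 C26 ketone
Product: 36 C26 alcohol
Conditions: NaBH4, MeOH/CH2Cl2, −78 °C
Reagents that add atoms: none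
Why: Borohydride at low temperature reduces the inductively activated saturated ketone faster than the hindered conjugated enone or the ester; the new carbinol centre is temporary and either epimer serves.

Step 22
Reactants: 36 C26 alcohol
Product: 37 C26 tert-butyldimethylsilyl ether
Conditions: TBSOTf, 2,6-lutidine, CH2Cl2, 0 °C
Reagents that add atoms: tert-butyldimethylsilyl trifluoromethanesulfonate, CC(C)(C)[Si](C)(C)OS(=O)(=O)C(F)(F)F
Why: Silyl triflate protects the hindered secondary alcohol, which must stay masked through the reductive cyclisation and the enolate step.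

Step 23
Reactants: 37 C26 silyl ether
Product: 38 C20 primary alcohol
Conditions: HF·pyridine, pyridine, THF, 0 °C
Reagents that add atoms: none
Why: Buffered HF cleaves the primary silyl ether much faster than the secondary one flanked by C21 and C2.

Step 24
Reactants: 38 C20 primary alcohol
Product: 39 C20 aldehyde
Conditions: Dess–Martin periodinane, NaHCO3, CH2Cl2, 0 °C→rt
Reagents that add atoms: none
Why: Neutral hypervalent-iodine oxidation; the aldehyde sits on quaternary C21, cannot enolise, and is used at once.

Step 25
Reactants: 39 C20 aldehyde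
Product: 41 hexacyclic lactone ketone (ring C and lactone closed; C12 ketone), via hydroxy ester 40 (not isolated)
Conditions: SmI2 (2.5 equiv), HMPA, t-BuOH, THF, −78 °C→rt
Reagents that add atoms: none
Why: SmI2 ketyl–olefin cyclisation (five-exo-trig) onto the β-carbon of the enone forms C20–C14 and quaternary C14; the tether through C21–C22–C23 fixes the face at C14. The ketyl oxygen prefers to lie anti to the enone carbon C13 and therefore cis to the C15 chain, so the trivalent samarium alkoxide closes the δ-lactone on the methyl ester as the mixture warms.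

Step 26
Reactants: 41 hexacyclic lactone ketone
Product: 42 C12 enol triflate (C12=C13)
Conditions: KN(SiMe3)2 (0.95 equiv), THF, −78→0 °C; then PhNTf2, −78 °C→rt
Reagents that add atoms: N-phenylbis(trifluoromethanesulfonimide), FC(F)(F)S(=O)(=O)N(c1ccccc1)S(=O)(=O)C(F)(F)F
Why: Enol triflate formation under equilibrating conditions: with a slight deficit of base the enolates interconvert through the remaining ketone, and cyclopentanones strongly favour the more substituted enolate, here C12=C13. The ketone is more acidic than the lactone.

Step 27
Reactants: 42 C12 enol triflate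
Product: 43 C12=C13 alkene
Conditions: Pd(OAc)2 (10 mol %), PPh3, n-Bu3N, HCO2H, DMF, 60 °C
Reagents that add atoms: none
Why: Palladium-catalysed formate reduction of an alkenyl triflate; zerovalent palladium inserts, formate supplies hydride, and the alkene stays where the triflate was.

Step 28
Reactants: 43 C12=C13 alkene
Product: 44 C26 alcohol
Conditions: HF·pyridine, THF, rt→40 °C
Reagents that add atoms: none
Why: Acidic fluoride removes the last silyl ether without touching the lactone or the benzyl ether.

Step 29
Reactants: 44 C26 alcohol
Product: 45 O24-benzyl ether of the target (C26 ketone)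
Conditions: Dess–Martin periodinane, NaHCO3, CH2Cl2, rt; then DBU (cat.), CH2Cl2, rt if C2 needs equilibration
Reagents that add atoms: none
Why: Oxidation of the only free hydroxyl restores the C26 ketone; C2 is now α to it and a trace of base brings it to the preferred, natural configuration.

Step 30
Reactants: 45 O24-benzyl ether of the target
Product: 46 target CNP0180795.1
Conditions: BCl3, C6HMe5, CH2Cl2, −78 °C; then MeOH
Reagents that add atoms: none
Why: Lewis-acid debenzylation with pentamethylbenzene as cation scavenger frees the neopentyl alcohol at low temperature; hydrogenolysis is avoided because of the C12=C13 alkene.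

## Compound list

1 | cyclopent-2-en-1-one | O=C1C=CCC1 | starting material
2 | potassium vinyltrifluoroborate | [K+].C=C[B-](F)(F)F | starting material
3 | (S)-3-vinylcyclopentan-1-one | C=C[C@H]1CCC(=O)C1 | intermediate
4 | (7S)-7-vinyl-1,4-dioxaspiro[4.4]nonane | C=C[C@H]1CCC2(C1)OCCO2 | intermediate
5 | 4-bromofuran-2(5H)-one | O=C1OCC(Br)=C1 | starting material
6 | 9-{2-[(7S)-1,4-dioxaspiro[4.4]nonan-7-yl]ethyl}-9-borabicyclo[3.3.1]nonane | B1(CC[C@H]2CCC3(C2)OCCO3)C2CCCC1CCC2 | intermediate (not isolated)
7 | 4-{2-[(7S)-1,4-dioxaspiro[4.4]nonan-7-yl]ethyl}furan-2(5H)-one | O=C1OCC(CC[C@H]2CCC3(C2)OCCO3)=C1 | intermediate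
8 | (4S)-4-{2-[(7S)-1,4-dioxaspiro[4.4]nonan-7-yl]ethyl}dihydrofuran-2(3H)-one | O=C1OC[C@@H](CC[C@H]2CCC3(C2)OCCO3)C1 | intermediate
9 | benzyl chloromethyl ether | ClCOCc1ccccc1 | starting material
10 | (3R,4S)-3-(benzyloxymethyl)-4-{2-[(7S)-1,4-dioxaspiro[4.4]nonan-7-yl]ethyl}dihydrofuran-2(3H)-one | O=C1OC[C@@H](CC[C@H]2CCC3(C2)OCCO3)[C@@H]1COCc1ccccc1 | intermediate
11 | 2-methylidenepropane-1,3-diol | C=C(CO)CO | starting material
12 | 2-{[(tert-butyldimethylsilyl)oxy]methyl}prop-2-en-1-ol | C=C(CO)CO[Si](C)(C)C(C)(C)C | intermediate
13 | {[2-(bromomethyl)prop-2-en-1-yl]oxy}(tert-butyl)dimethylsilane | C=C(CBr)CO[Si](C)(C)C(C)(C)C | intermediate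
14 | (3S,4S)-3-(benzyloxymethyl)-3-[2-(TBSO-methyl)allyl]-4-{2-[(7S)-1,4-dioxaspiro[4.4]nonan-7-yl]ethyl}dihydrofuran-2(3H)-one | O=C1OC[C@@H](CC[C@H]2CCC3(C2)OCCO3)[C@]1(COCc1ccccc1)CC(=C)CO[Si](C)(C)C(C)(C)C | intermediate
15 | methyllithium | [Li]C | starting material
16 | hydroxy methyl ketone (open form; C6, C9, C23 as in the target) | CC(=O)[C@@](COCc1ccccc1)(CC(=C)CO[Si](C)(C)C(C)(C)C)[C@@H](CO)CC[C@H]1CCC2(C1)OCCO2 | intermediate
17 | C5 triethylsilyl ether of 16 | CC(=O)[C@@](COCc1ccccc1)(CC(=C)CO[Si](C)(C)C(C)(C)C)[C@@H](CO[Si](CC)(CC)CC)CC[C@H]1CCC2(C1)OCCO2 | intermediate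
18 | methyl bromoacetate | COC(=O)CBr | starting material
19 | γ-keto ester (ketal and silyl ethers intact) | COC(=O)CCC(=O)[C@@](COCc1ccccc1)(CC(=C)CO[Si](C)(C)C(C)(C)C)[C@@H](CO[Si](CC)(CC)CC)CC[C@H]1CCC2(C1)OCCO2 | intermediate
20 | hydroxy diketone | COC(=O)CCC(=O)[C@@](COCc1ccccc1)(CC(=C)CO[Si](C)(C)C(C)(C)C)[C@@H](CO)CC[C@H]1CCC(=O)C1 | intermediate
21 | bicyclic enone alcohol (rings D and E) | OC[C@H]1CC[C@H]2CCC(=O)C2=C(CCC(=O)OC)[C@@]1(COCc1ccccc1)CC(=C)CO[Si](C)(C)C(C)(C)C | intermediate
22 | bicyclic enone C5 azide | [N-]=[N+]=NC[C@H]1CC[C@H]2CCC(=O)C2=C(CCC(=O)OC)[C@@]1(COCc1ccccc1)CC(=C)CO[Si](C)(C)C(C)(C)C | intermediate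
23 | azido ketone (C21 ketone) | [N-]=[N+]=NC[C@H]1CC[C@H]2CCC(=O)C2=C(CCC(=O)OC)[C@@]1(COCc1ccccc1)CC(=O)CO[Si](C)(C)C(C)(C)C | intermediate
24 | iminophosphorane of 23 | c1ccc(cc1)P(c1ccccc1)(c1ccccc1)=NC[C@H]1CC[C@H]2CCC(=O)C2=C(CCC(=O)OC)[C@@]1(COCc1ccccc1)CC(=O)CO[Si](C)(C)C(C)(C)C | intermediate (not isolated)
25 | tricyclic ketimine (rings B, D, E; C20 as CH2OTBS, C24 as CH2OBn, C17 methyl ester) | CC(C)(C)[Si](C)(C)OCC1=NC[C@H]2CC[C@H]3CCC(=O)C3=C(CCC(=O)OC)[C@@]2(COCc2ccccc2)C1 | intermediate
26 | nitromethane | C[N+](=O)[O-] | starting material
27 | acetaldehyde | CC=O | starting material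
28 | 1-nitropropan-2-ol (racemic) | CC(O)C[N+](=O)[O-] | intermediate
29 | (E)-1-nitroprop-1-ene | C/C=C/[N+](=O)[O-] | intermediate
30 | (trimethylsilyl)methyl trifluoromethanesulfonate | C[Si](C)(C)COS(=O)(=O)C(F)(F)F | starting material
31 | N-(trimethylsilylmethyl)iminium triflate of 25 | CC(C)(C)[Si](C)(C)OCC1=[N+](C[Si](C)(C)C)C[C@H]2CC[C@H]3CCC(=O)C3=C(CCC(=O)OC)[C@@]2(COCc2ccccc2)C1.[O-]S(=O)(=O)C(F)(F)F | intermediate (not isolated)
32 | azomethine ylide (C3–N4–C21) | CC(C)(C)[Si](C)(C)OCC1=[N+]([CH2-])C[C@H]2CC[C@H]3CCC(=O)C3=C(CCC(=O)OC)[C@@]2(COCc2ccccc2)C1 | intermediate (not isolated)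
33 | nitro indolizidine (ring A closed, aza-quaternary C21) | C[C@@H]1CN2C[C@H]3CC[C@H]4CCC(=O)C4=C(CCC(=O)OC)[C@@]3(COCc3ccccc3)C[C@]2(CO[Si](C)(C)C(C)(C)C)[C@H]1[N+](=O)[O-] | intermediate
34 | sodium nitronate of 33 | C[C@@H]1CN2C[C@H]3CC[C@H]4CCC(=O)C4=C(CCC(=O)OC)[C@@]3(COCc3ccccc3)C[C@]2(CO[Si](C)(C)C(C)(C)C)C1=[N+]([O-])[O-].[Na+] | intermediate (not isolated)
35 | C26 ketone | C[C@@H]1CN2C[C@H]3CC[C@H]4CCC(=O)C4=C(CCC(=O)OC)[C@@]3(COCc3ccccc3)C[C@]2(CO[Si](C)(C)C(C)(C)C)C1=O | intermediate
36 | C26 alcohol | C[C@@H]1CN2C[C@H]3CC[C@H]4CCC(=O)C4=C(CCC(=O)OC)[C@@]3(COCc3ccccc3)C[C@]2(CO[Si](C)(C)C(C)(C)C)[C@@H]1O | intermediate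
37 | C26 TBS ether (C20 also TBS) | C[C@@H]1CN2C[C@H]3CC[C@H]4CCC(=O)C4=C(CCC(=O)OC)[C@@]3(COCc3ccccc3)C[C@]2(CO[Si](C)(C)C(C)(C)C)[C@@H]1O[Si](C)(C)C(C)(C)C | intermediate
38 | C20 primary alcohol | C[C@@H]1CN2C[C@H]3CC[C@H]4CCC(=O)C4=C(CCC(=O)OC)[C@@]3(COCc3ccccc3)C[C@]2(CO)[C@@H]1O[Si](C)(C)C(C)(C)C | intermediate
39 | C20 aldehyde | C[C@@H]1CN2C[C@H]3CC[C@H]4CCC(=O)C4=C(CCC(=O)OC)[C@@]3(COCc3ccccc3)C[C@]2(C=O)[C@@H]1O[Si](C)(C)C(C)(C)C | intermediate
40 | C20 hydroxy ester (ring C closed, lactone open) | C[C@@H]1CN2C[C@H]3CC[C@H]4CCC(=O)[C@H]4[C@@]5(CCC(=O)OC)[C@H](O)[C@@]2(C[C@@]35COCc3ccccc3)[C@@H]1O[Si](C)(C)C(C)(C)C | intermediate (not isolated)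
41 | hexacyclic lactone ketone (C12 ketone) | C[C@@H]1CN2C[C@H]3CC[C@H]4CCC(=O)[C@H]4[C@@]45CCC(=O)O[C@@H]4[C@@]2(C[C@@]35COCc3ccccc3)[C@@H]1O[Si](C)(C)C(C)(C)C | intermediate
42 | C12 enol triflate | C[C@@H]1CN2C[C@H]3CC[C@H]4CCC(OS(=O)(=O)C(F)(F)F)=C4[C@@]45CCC(=O)O[C@@H]4[C@@]2(C[C@@]35COCc3ccccc3)[C@@H]1O[Si](C)(C)C(C)(C)C | intermediate
43 | C12=C13 alkene (O24-benzyl, O26-TBS) | C[C@@H]1CN2C[C@H]3CC[C@H]4CCC=C4[C@@]45CCC(=O)O[C@@H]4[C@@]2(C[C@@]35COCc3ccccc3)[C@@H]1O[Si](C)(C)C(C)(C)C | intermediate
44 | C26 alcohol (O24-benzyl) | C[C@@H]1CN2C[C@H]3CC[C@H]4CCC=C4[C@@]45CCC(=O)O[C@@H]4[C@@]2(C[C@@]35COCc3ccccc3)[C@@H]1O | intermediate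
45 | O24-benzyl ether of the target | C[C@@H]1CN2C[C@H]3CC[C@H]4CCC=C4[C@@]45CCC(=O)O[C@@H]4[C@@]2(C[C@@]35COCc3ccccc3)C1=O | intermediate
46 | CNP0180795.1 | C[C@@H]1CN2C[C@H]3CC[C@H]4CCC=C4[C@@]45CCC(=O)O[C@@H]4[C@@]2(C[C@@]35CO)C1=O | target

## Step count and least certain steps

Total step count: 30. Longest linear sequence: 26 steps (steps 1–5, 8–16 and 19–30); steps 6–7 and 17–18 prepare reagents 13 and 29.

**Step 19 (key step).** The most likely failure is loss of the dipole by proton transfer before it can add: the iminium salt has acidic hydrogens on C20 and C22 and can tautomerise to an enamine under fluoride, and the ylide can quench itself by a 1,4-proton shift. Second in likelihood is insufficient facial discrimination at C21, since either face suffers one 1,3-interaction across ring B.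
Fallback: a stepwise ionic route from 25 back to 33. Commercial (R)-3-bromo-2-methylpropan-1-ol is converted with NaNO2 into (S)-2-methyl-3-nitropropan-1-ol F1 and then with Tf2O/pyridine into (S)-2-methyl-3-nitropropyl triflate F2. N-Alkylation of 25 with F2 gives the N-(2-methyl-3-nitropropyl)iminium triflate F3, and triethylamine then triggers an intramolecular nitro-Mannich closure of C26 onto C21. This is the same five-membered iminium closure that operates in aza-Cope–Mannich cascades. It returns to the route at 33 with C2 already set from the chiral pool, and the closure is reversible, so the C21 epimers can equilibrate.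

**Step 13.** The aldol addition onto the C14 ketone, which is flanked by quaternary C23, may stall at an unfavourable equilibrium, and a seven-membered closure is slower than intermolecular condensation of the cyclopentanone.
Fallback: a palladium-catalysed ketone α-alkenylation from 19 back to 21. KN(SiMe3)2/PhNTf2 converts the C14 ketone of 19, which can enolise only toward C15, into the alkenyl triflate F4. AcOH/THF/H2O releases the cyclopentanone and the C5 alcohol to give the keto alkenyl triflate F5. Pd(PPh3)4 and KOt-Bu in THF then couple the ketone enolate with the alkenyl triflate (only C13 can reach) to give the β,γ-unsaturated bicyclic ketone F6, which the base isomerises into conjugation, giving 21.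

**Step 25.** The aldehyde is α to the amine, so electron transfer may end in reductive cleavage of the C21–N4 bond or in simple reduction of the aldehyde or enone without ring closure. Chelation of samarium between the ketyl oxygen and the C12 oxygen could also turn the C20 oxygen away from the C15 chain and block lactonisation.
Fallback: from 39, an O-stannyl ketyl radical cyclisation (Bu3SnH, AIBN, benzene, 80 °C) makes the same C20–C14 bond by a radical chain, without a second electron transfer and so without the elimination path; it passes through 40 and returns to 41 after acid-promoted lactonisation. No new compound is needed.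

**Step 26.** Deprotonation may stay under kinetic control at the accessible C11 methylene, or equilibration may be incomplete because the C13 position is crowded by quaternary C14; either leads to triflation on the wrong side.
Fallback: from 41, condensation with tosylhydrazine gives the C12 tosylhydrazone F7, and an aprotic Bamford–Stevens reaction (NaH, toluene, 110 °C) generates the carbene, which takes the tertiary C13 hydrogen in a 1,2-shift and gives the more substituted alkene 43 directly, rejoining the route there.

## Further compounds

F1 | step 19 | (S)-2-methyl-3-nitropropan-1-ol | C[C@@H](C[N+](=O)[O-])CO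
F2 | step 19 | (S)-2-methyl-3-nitropropyl trifluoromethanesulfonate | C[C@@H](C[N+](=O)[O-])COS(=O)(=O)C(F)(F)F
F3 | step 19 | N-[(R)-2-methyl-3-nitropropyl]iminium triflate of 25 | CC(C)(C)[Si](C)(C)OCC1=[N+](C[C@@H](C)C[N+](=O)[O-])C[C@H]2CC[C@H]3CCC(=O)C3=C(CCC(=O)OC)[C@@]2(COCc2ccccc2)C1.[O-]S(=O)(=O)C(F)(F)F
F4 | step 13 | C14 alkenyl triflate of 19 (C14=C15, either alkene isomer) | COC(=O)CC=C(OS(=O)(=O)C(F)(F)F)[C@@](COCc1ccccc1)(CC(=C)CO[Si](C)(C)C(C)(C)C)[C@@H](CO[Si](CC)(CC)CC)CC[C@H]1CCC2(C1)OCCO2
F5 | step 13 | keto alkenyl triflate (cyclopentanone and C5–OH free) | COC(=O)CC=C(OS(=O)(=O)C(F)(F)F)[C@@](COCc1ccccc1)(CC(=C)CO[Si](C)(C)C(C)(C)C)[C@@H](CO)CC[C@H]1CCC(=O)C1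
F6 | step 13 | β,γ-unsaturated bicyclic ketone (C14=C15; C13 epimers) | OC[C@H]1CC[C@H]2CCC(=O)C2C(=CCC(=O)OC)[C@@]1(COCc1ccccc1)CC(=C)CO[Si](C)(C)C(C)(C)C
F0 | step 25 | none | none
F7 | step 26 | C12 tosylhydrazone of 41 | C[C@@H]1CN2C[C@H]3CC[C@H]4CCC(=NNS(=O)(=O)c6ccc(C)cc6)[C@H]4[C@@]45CCC(=O)O[C@@H]4[C@@]2(C[C@@]35COCc3ccccc3)[C@@H]1O[Si](C)(C)C(C)(C)C
A1 | alternative 1 | 7,8-didehydro target | C[C@@H]1CN2C[C@H]3C=C[C@H]4CCC=C4[C@@]45CCC(=O)O[C@@H]4[C@@]2(C[C@@]35CO)C1=O
A2 | alternative 2 | pentacyclic diene with ring D closed | C[C@@H]1CN2C[C@H]3CC[C@H]4CCC=C4[C@@]5(/C=C/COCc6ccc(OC)cc6)[C@H](O[Si](CC)(CC)CC)[C@@]2(C[C@@]35CO[Si](c7ccccc7)(c8ccccc8)C(C)(C)C)C1=O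
A3 | alternative 3 | hexacyclic C11 enone | C[C@@H]1CN2C[C@H]3CC[C@H]4CC(=O)C=C4[C@@]45CCC(=O)O[C@@H]4[C@@]2(C[C@@]35CO[Si](C)(C)C(C)(C)C)C1=O
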